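**Remark:** guaiane numbering (C1–C15) is used for all intermediates. Ring A is the cyclopentane, ring B the cycloheptane, ring C the γ-lactone, ring D the bridging dihydropyran. α is the face of H1 and H5 in the target. The ester at C8 is the (2R)-2-methylbutanoate, as the SMILES states.

## Retrosynthetic overview

1. The target is a 1α,5α-cis-fused guaian-6α,12-olide whose 4β-oxygen bridges to C14 as an enol ether (ring D). Ring D is closed late by cyclodehydration of a C14 aldehyde onto the 4β-hydroxyl, after the α-methylene group and the C8 ester are in place.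
2. C4 with its CH2OH group comes from convex-face addition of a hydroxymethyl anion equivalent to a cis-fused hydroazulen-4-one.
3. Key disconnection: ring A is cut at C1–C2 and C3–C4, a nickel-catalysed reductive (3+2) cycloaddition of a ring-B enoate with ethynyltrimethylsilane (a masked CH2–CH2 unit). The enabling feature is that ring A shares only the C1–C5 bond with ring B, C4 is an oxygen-bearing carbon on C5, and C2–C3 is a bare CH2–CH2. C4(=O)–C5=C1 is therefore a cyclohept-1-ene-1-carboxylate whose two electrophilic carbons (acyl C4, β-carbon C1) are joined to one two-carbon partner by polarity reversal at nickel.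
4. Ring B is closed by ring-closing metathesis (C1=C5). C7 and C8 come from diethyl (S)-malate (Fráter–Seebach alkylation), C9 and C10 from an Evans crotonate aldol, C6 from a Felkin-controlled vinylalumination.
5. Ring order: temporary 1,3-dioxane, then γ-lactone C, cycloheptene B, cyclopentanone A (key step), dihydropyran D.

Key step: step 11

## Route

Step 1
Reactants: 1 diethyl (S)-malate; 2 tert-butyl bromoacetate
Product: 3 anti-alkylated triester (3-tert-butyl 1,2-diethyl (1S,2R)-1-hydroxypropane-1,2,3-tricarboxylate)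
Conditions: LiN(i-Pr)2 (2.2 equiv), THF, −78 → −20 °C; then 2, −78 → −10 °C; aq. NH4Cl
Reagents that add atoms: none
Why: Fráter–Seebach alkylation, in which the lithium alkoxide–enolate dianion of the β-hydroxy ester is alkylated anti to the alkoxide, should set C7 relative to the malate carbinol C8.

Step 2
Reactants: 3 anti-alkylated triester
Product: 4 C8 tert-butyldimethylsilyl ether
Conditions: TBSOTf, 2,6-lutidine, CH2Cl2, 0 °C
Reagents that add atoms: tert-butyldimethylsilyl trifluoromethanesulfonate, CC(C)(C)[Si](C)(C)OS(=O)(=O)C(F)(F)F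
Why: Silyl triflate silylation of a hindered secondary alcohol should give a non-chelating ether, which is wanted for the later Felkin addition at C6.

Step 3
Reactants: 4 C8 silyl ether
Product: 5 C9 aldehyde
Conditions: i-Bu2AlH (1.05 equiv), CH2Cl2, −78 °C; aq. KNaC4H4O6 work-up
Reagents that add atoms: none
Why: Low-temperature half-reduction with i-Bu2AlH should select the α-silyloxy ethyl ester, the more electrophilic of the two ethyl esters, while the tert-butyl ester is inert.

Step 4
Reactants: 6 (S)-4-benzyloxazolidin-2-one; 7 (E)-but-2-enoyl chloride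
Product: 8 (S)-4-benzyl-3-[(E)-but-2-enoyl]oxazolidin-2-one
Conditions: n-BuLi, THF, −78 °C; then 7, −78 → 0 °C
Reagents that add atoms: none
Why: N-acylation of the lithiated oxazolidinone with the acid chloride is a standard imide synthesis.

Step 5
Reactants: 5 C9 aldehyde; 8 crotonate imide
Product: 9 syn-aldol adduct (C9 hydroxyl, C10 vinyl, C14 imide)
Conditions: 8, Bu2BOTf, Et3N, CH2Cl2, −78 → 0 °C; then 5, −78 → 0 °C; pH 7 buffer, MeOH, H2O2, 0 °C
Reagents that add atoms: none
Why: Evans syn-aldol reaction of the (Z)-boron dienolate at its α-carbon through a Zimmerman–Traxler transition state should set C9 and C10 under auxiliary control, overriding the bias of the α-silyloxy aldehyde.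

Step 6
Reactants: 9 syn-aldol adduct
Product: 10 C9,C14 1,3-diol
Conditions: NaBH4, THF/H2O (4:1), 0 °C → rt
Reagents that add atoms: none
Why: Borohydride reduction of the activated imide carbonyl (reductive removal of the auxiliary) should leave the ethyl and tert-butyl esters untouched.

Step 7
Reactants: 10 1,3-diol
Product: 11 cis-disubstituted 2,2-dimethyl-1,3-dioxane (acetonide of O9 and O14)
Conditions: Me2C(OMe)2, PPTS (cat.), CH2Cl2, rt
Reagents that add atoms: 2,2-dimethoxypropane, COC(C)(C)OC
Why: Acid-catalysed transketalisation should give the six-membered acetonide, which also stops lactonisation of the C9 hydroxyl onto the C6 ester.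

Step 8
Reactants: 11 acetonide
Product: 12 C6 aldehyde
Conditions: i-Bu2AlH (1.1 equiv), toluene, −78 °C; aq. KNaC4H4O6 work-up
Reagents that add atoms: none
Why: Half-reduction of the remaining ethyl ester with i-Bu2AlH at low temperature should stop at the aldehyde, the tert-butyl ester being too hindered to react.

Step 9
Reactants: 12 C6 aldehyde; 13 methyl propiolate
Product: 15 trans-γ-lactone diene, via hydroxy ester 14 (not isolated)
Conditions: 13, i-Bu2AlH, NMO, THF, 0 °C; then 12, 0 °C → rt; aq. KNaC4H4O6 work-up; then CSA (10 mol%), CH2Cl2, rt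
Reagents that add atoms: none
Why: Vinylalumination (a Morita–Baylis–Hillman-type adduct from an α-acrylate anion equivalent) should add to the aldehyde under Felkin–Anh control reinforced by the 1,3-anti effect of the β-silyloxy group, setting C6 (oxygen α, trans to the C7 side chain), and acid should then close the γ-lactone with loss of tert-butanol.

Step 10
Reactants: 15 trans-γ-lactone diene
Product: 16 ring-B enoate (methyl cyclohept-1(5)-ene-carboxylate fused to lactone and dioxane)
Conditions: second-generation Hoveyda–Grubbs catalyst, RuCl2(H2IMes)(=CH-C6H4-2-O-i-Pr) (5 mol%), toluene (5 mM), 80 °C, argon sparge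
Reagents that add atoms: none
Why: Ring-closing metathesis between the vinyl group and the 2-substituted acrylate should give the seven-membered trisubstituted enoate, the lactone and the dioxane holding the two alkenes within reach.

Step 11
Reactants: 16 ring-B enoate; 17 ethynyltrimethylsilane
Product: 18 3-trimethylsilyl cyclopent-2-en-4-one (ring A closed, 1αH, 5αH)
Conditions: Ni(cod)2 (10 mol%), PBu3 (20 mol%), Et3B (3 equiv), 17 (2 equiv), MeOH/THF (1:8), 50 °C
Reagents that add atoms: none
Why: Zerovalent nickel should couple the enoate and the alkyne by oxidative cyclisation to a seven-membered nickelacycle (a nickel O-enolate), in which the new C1–C2 bond joins the enoate β-carbon to the unsubstituted alkyne carbon while the silicon-bearing carbon stays on nickel; methanol protonates C5, the alkenylnickel adds to the acyl carbon C4 with loss of methoxide (C3–C4 bond), and Et3B returns divalent nickel to zerovalent nickel. The closest known reaction type is the nickel-catalysed reductive (3+2) cycloaddition of enoates with alkynes to cyclopent-2-enones under exactly this catalyst system. Ring A closes by an intermolecular C–C coupling at C1 followed by a 5-exo-trig acyl substitution at C4. C1 is controlled by the two flanking allylic centres, C10 (C14 on the α face, held by the cis-fused dioxane) and C6 (lactone oxygen α), so the nickel–alkyne unit should enter from the β face; C5 follows because only the cis ring fusion (H5 α, protonation on the convex face) lets the alkenylnickel reach C4. The step needs chemoselectivity for the conjugated ester over the saturated lactone, which the need for an alkene-bound nickel secures, and regioselectivity in the alkyne, which the silyl group secures while also suppressing alkyne oligomerisation and being removable in the next step.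

Step 12
Reactants: 18 silyl cyclopentenone
Product: 20 cis-fused cyclopentan-4-one, via α-silyl ketone 19 (not isolated)
Conditions: H2 (1 atm), 10% Pd/C, EtOAc, rt; then K2CO3 (cat.), MeOH, 0 °C
Reagents that add atoms: none
Why: Heterogeneous hydrogenation of the enone C2=C3 bond followed by protodesilylation of the α-silyl ketone should give the C2H2–C3H2 unit, no other reducible group being present.

Step 13
Reactants: 20 cyclopentan-4-one; 21 (chloromethyl)(isopropoxy)dimethylsilane (as its Grignard reagent)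
Product: 23 4β,15-diol, via silylmethyl carbinol 22 (not isolated)
Conditions: 21, Mg, THF; then 20, THF, −78 → 0 °C; then KF, KHCO3, 30% H2O2, THF/MeOH, rt
Reagents that add atoms: hydrogen peroxide, OO
Why: Grignard addition of the hydroxymethyl anion equivalent from the convex α face of the cis-fused bicycle should set C4 (hydroxyl β, CH2 α), and Tamao–Fleming oxidation should turn the C–Si bond into C15–OH.

Step 14
Reactants: 23 4β,15-diol
Product: 24 15-O-tert-butyldiphenylsilyl ether
Conditions: TBDPSCl, imidazole, CH2Cl2, 0 °C → rt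
Reagents that add atoms: tert-butyl(chloro)diphenylsilane, CC(C)(C)[Si](Cl)(c1ccccc1)c1ccccc1
Why: Silylation should be selective for the primary hydroxyl, the tertiary C4 hydroxyl being unreactive.

Step 15
Reactants: 24 15-O-silyl ether; 25 N,N-dimethylmethyleneiminium iodide (Eschenmoser's salt)
Product: 28 α-methylene lactone, via Mannich base 26 (not isolated), via ammonium iodide 27 (not isolated)
Conditions: LiN(i-Pr)2 (2.5 equiv), THF, −78 °C; 25, −78 → 0 °C; then MeI, MeOH, rt; then aq. NaHCO3, EtOAc, rt
Reagents that add atoms: none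
Why: Lactone enolate Mannich reaction, N-methylation and Hofmann-type elimination is the standard α-methylenation of a γ-lactone, and it is done here before any enolisable ester is present.

Step 16
Reactants: 28 α-methylene lactone
Product: 29 8β-alcohol
Conditions: HF·pyridine, pyridine, THF, 0 °C → rt
Reagents that add atoms: none
Why: Buffered HF·pyridine desilylation should cleave the secondary tert-butyldimethylsilyl ether much faster than the neopentyl-type tert-butyldiphenylsilyl ether, and the acetonide is stable to it.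

Step 17
Reactants: 29 8β-alcohol; 30 (R)-2-methylbutanoic acid
Product: 31 8β-(2R)-2-methylbutanoate
Conditions: 30, DIC, DMAP (cat.), CH2Cl2, 0 °C → rt
Reagents that add atoms: none
Why: Steglich esterification should acylate the only reactive hydroxyl (C4–OH is tertiary), low temperature and catalytic DMAP limiting epimerisation of the acid.

Step 18
Reactants: 31 8β-ester acetonide
Product: 32 9α,14-diol
Conditions: AcOH/H2O/THF (3:1:1), 40 °C
Reagents that add atoms: none
Why: Mild aqueous acid hydrolysis of the acetonide should be tolerated by the silyl ether, the esters and the α-methylene lactone.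

Step 19
Reactants: 32 9α,14-diol
Product: 33 C14 aldehyde (10βH)
Conditions: TEMPO (10 mol%), PhI(OAc)2 (1.1 equiv), CH2Cl2, rt
Reagents that add atoms: none
Why: TEMPO/PhI(OAc)2 oxidation should select the primary C14 alcohol in the presence of the secondary C9 and tertiary C4 hydroxyls.

Step 20
Reactants: 33 C14 aldehyde
Product: 35 bridged enol ether (9α-alcohol), via lactol 34 (not isolated)
Conditions: PPTS (20 mol%), 4 Å molecular sieves, benzene, 70 °C
Reagents that add atoms: none
Why: Acid-catalysed cyclodehydration should epimerise C10 by enolisation, trap the 14β-aldehyde with the 4β-hydroxyl as the bridged lactol, and lose water through the oxocarbenium ion to give the cyclic enol ether, in which C10 is no longer a stereocentre.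

Step 21
Reactants: 35 bridged enol ether
Product: 36 9α-acetate
Conditions: Ac2O, pyridine, DMAP (cat.), CH2Cl2, 0 °C
Reagents that add atoms: acetic anhydride, CC(=O)OC(C)=O
Why: Acetylation of the remaining allylic secondary hydroxyl runs under basic conditions that do not ionise the enol ether.

Step 22
Reactants: 36 9α-acetate
Product: 37 CNP0013863.3 (target)
Conditions: Bu4NF, AcOH (1:1), THF, 0 °C → rt
Reagents that add atoms: none
Why: Acetic acid-buffered fluoride desilylation of the primary silyl ether is near-neutral and should spare the enol ether, the allylic acetate, both esters and the α-methylene lactone.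

## Compound list

1 | diethyl (S)-malate | CCOC(=O)C[C@H](O)C(=O)OCC | starting material
2 | tert-butyl bromoacetate | BrCC(=O)OC(C)(C)C | starting material
3 | 3-tert-butyl 1,2-diethyl (1S,2R)-1-hydroxypropane-1,2,3-tricarboxylate | CCOC(=O)[C@H](CC(=O)OC(C)(C)C)[C@H](O)C(=O)OCC | intermediate
4 | 3-tert-butyl 1,2-diethyl (1S,2R)-1-[(tert-butyldimethylsilyl)oxy]propane-1,2,3-tricarboxylate | CCOC(=O)[C@H](CC(=O)OC(C)(C)C)[C@H](O[Si](C)(C)C(C)(C)C)C(=O)OCC | intermediate
5 | 4-tert-butyl 1-ethyl (2R)-2-[(1S)-1-[(tert-butyldimethylsilyl)oxy]-2-oxoethyl]butanedioate (C9 aldehyde) | CCOC(=O)[C@H](CC(=O)OC(C)(C)C)[C@H](O[Si](C)(C)C(C)(C)C)C=O | intermediate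
6 | (S)-4-benzyloxazolidin-2-one | O=C1N[C@@H](Cc2ccccc2)CO1 | starting material
7 | (E)-but-2-enoyl chloride | C/C=C/C(Cl)=O | starting material
8 | (S)-4-benzyl-3-[(E)-but-2-enoyl]oxazolidin-2-one | C/C=C/C(=O)N1[C@@H](Cc2ccccc2)COC1=O | intermediate
9 | syn-aldol adduct: acyclic C6–C10 chain with C6 ethyl ester, C7 CH2CO2t-Bu, C8 OTBS, C9 OH, C10 vinyl and C14 N-acyloxazolidinone (7R,8S,9S,10S) | CCOC(=O)[C@H](CC(=O)OC(C)(C)C)[C@H](O[Si](C)(C)C(C)(C)C)[C@@H](O)[C@H](C=C)C(=O)N1[C@@H](Cc2ccccc2)COC1=O | intermediate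
10 | C9,C14 1,3-diol of the same chain | CCOC(=O)[C@H](CC(=O)OC(C)(C)C)[C@H](O[Si](C)(C)C(C)(C)C)[C@@H](O)[C@H](C=C)CO | intermediate
11 | acetonide: cis-4,5-disubstituted 2,2-dimethyl-1,3-dioxane (C9 at position 4, C10 with vinyl at position 5) | CCOC(=O)[C@H](CC(=O)OC(C)(C)C)[C@H](O[Si](C)(C)C(C)(C)C)[C@H]1OC(C)(C)OC[C@H]1C=C | intermediate
12 | C6 aldehyde of 11 | O=C[C@H](CC(=O)OC(C)(C)C)[C@H](O[Si](C)(C)C(C)(C)C)[C@H]1OC(C)(C)OC[C@H]1C=C | intermediate
13 | methyl propiolate | C#CC(=O)OC | starting material
14 | methyl 2-methylidene-3-hydroxy ester (6α-OH, Morita–Baylis–Hillman-type adduct) | C=C(C(=O)OC)[C@@H](O)[C@H](CC(=O)OC(C)(C)C)[C@H](O[Si](C)(C)C(C)(C)C)[C@H]1OC(C)(C)OC[C@H]1C=C | intermediate (not isolated)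
15 | trans-γ-lactone (6α,12-olide) with 1-(methoxycarbonyl)vinyl at C6 and the silyloxy-dioxanyl side chain at C7 | C=C(C(=O)OC)[C@H]1OC(=O)C[C@@H]1[C@H](O[Si](C)(C)C(C)(C)C)[C@H]1OC(C)(C)OC[C@H]1C=C | intermediate
16 | ring-B enoate: methyl cyclohept-1(5)-ene-carboxylate, 6α,12-olide, 8β-OTBS, 9α,14-O-isopropylidene, 10βH | COC(=O)C1=C[C@@H]2COC(C)(C)O[C@@H]2[C@@H](O[Si](C)(C)C(C)(C)C)[C@H]2CC(=O)O[C@H]12 | intermediate
17 | ethynyltrimethylsilane | C#C[Si](C)(C)C | starting material
18 | 3-(trimethylsilyl)-15-norguai-2-en-4-one, 1αH,5αH, with lactone, silyl ether and acetonide as in 16 | O=C1C([Si](C)(C)C)=C[C@H]2[C@@H]3COC(C)(C)O[C@@H]3[C@@H](O[Si](C)(C)C(C)(C)C)[C@H]3CC(=O)O[C@@H]3[C@@H]12 | intermediate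
19 | 3-(trimethylsilyl)-15-norguaian-4-one (C3 epimers) | O=C1C([Si](C)(C)C)C[C@H]2[C@@H]3COC(C)(C)O[C@@H]3[C@@H](O[Si](C)(C)C(C)(C)C)[C@H]3CC(=O)O[C@@H]3[C@@H]12 | intermediate (not isolated)
20 | 15-norguaian-4-one, 1αH,5αH | O=C1CC[C@H]2[C@@H]3COC(C)(C)O[C@@H]3[C@@H](O[Si](C)(C)C(C)(C)C)[C@H]3CC(=O)O[C@@H]3[C@@H]12 | intermediate
21 | (chloromethyl)(isopropoxy)dimethylsilane | CC(C)O[Si](C)(C)CCl | starting material
22 | 4β-hydroxy-4α-[(isopropoxydimethylsilyl)methyl] carbinol | CC(C)O[Si](C)(C)C[C@]1(O)CC[C@H]2[C@@H]3COC(C)(C)O[C@@H]3[C@@H](O[Si](C)(C)C(C)(C)C)[C@H]3CC(=O)O[C@@H]3[C@@H]12 | intermediate (not isolated)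
23 | 4β,15-diol | OC[C@]1(O)CC[C@H]2[C@@H]3COC(C)(C)O[C@@H]3[C@@H](O[Si](C)(C)C(C)(C)C)[C@H]3CC(=O)O[C@@H]3[C@@H]12 | intermediate
24 | 15-O-tert-butyldiphenylsilyl ether of 23 | CC(C)(C)[Si](OC[C@]1(O)CC[C@H]2[C@@H]3COC(C)(C)O[C@@H]3[C@@H](O[Si](C)(C)C(C)(C)C)[C@H]3CC(=O)O[C@@H]3[C@@H]12)(c1ccccc1)c1ccccc1 | intermediate
25 | N,N-dimethylmethyleneiminium iodide | C=[N+](C)C.[I-] | starting material
26 | 13-(dimethylamino) Mannich base (C11 epimers) | CC(C)(C)[Si](OC[C@]1(O)CC[C@H]2[C@@H]3COC(C)(C)O[C@@H]3[C@@H](O[Si](C)(C)C(C)(C)C)[C@H]3C(CN(C)C)C(=O)O[C@@H]3[C@@H]12)(c1ccccc1)c1ccccc1 | intermediate (not isolated)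
27 | 13-(trimethylammonio) iodide | CC(C)(C)[Si](OC[C@]1(O)CC[C@H]2[C@@H]3COC(C)(C)O[C@@H]3[C@@H](O[Si](C)(C)C(C)(C)C)[C@H]3C(C[N+](C)(C)C)C(=O)O[C@@H]3[C@@H]12)(c1ccccc1)c1ccccc1.[I-] | intermediate (not isolated)
28 | α-methylene lactone (11(13)-ene), 8β-OTBS, acetonide, 15-OTBDPS, 4β-OH | CC(C)(C)[Si](OC[C@]1(O)CC[C@H]2[C@@H]3COC(C)(C)O[C@@H]3[C@@H](O[Si](C)(C)C(C)(C)C)[C@H]3C(=C)C(=O)O[C@@H]3[C@@H]12)(c1ccccc1)c1ccccc1 | intermediate
29 | 8β-alcohol | CC(C)(C)[Si](OC[C@]1(O)CC[C@H]2[C@@H]3COC(C)(C)O[C@@H]3[C@@H](O)[C@H]3C(=C)C(=O)O[C@@H]3[C@@H]12)(c1ccccc1)c1ccccc1 | intermediate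
30 | (R)-2-methylbutanoic acid | CC[C@@H](C)C(=O)O | starting material
31 | 8β-[(2R)-2-methylbutanoyl]oxy acetonide | CC(C)(C)[Si](OC[C@]1(O)CC[C@H]2[C@@H]3COC(C)(C)O[C@@H]3[C@@H](OC(=O)[C@H](C)CC)[C@H]3C(=C)C(=O)O[C@@H]3[C@@H]12)(c1ccccc1)c1ccccc1 | intermediate
32 | 9α,14-diol | CC(C)(C)[Si](OC[C@]1(O)CC[C@H]2[C@H](CO)[C@H](O)[C@@H](OC(=O)[C@H](C)CC)[C@H]3C(=C)C(=O)O[C@@H]3[C@@H]12)(c1ccccc1)c1ccccc1 | intermediate
33 | 14-aldehyde (10βH), 9α-OH, 4β-OH | CC(C)(C)[Si](OC[C@]1(O)CC[C@H]2[C@H](C=O)[C@H](O)[C@@H](OC(=O)[C@H](C)CC)[C@H]3C(=C)C(=O)O[C@@H]3[C@@H]12)(c1ccccc1)c1ccccc1 | intermediate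
34 | bridged lactol (4β,14-epoxy-14-ol, 10αH, anomers) | C=C1C(=O)O[C@H]2[C@H]1[C@H](OC(=O)[C@H](C)CC)[C@@H](O)[C@@H]1C(O)O[C@@]3(CO[Si](c4ccccc4)(c4ccccc4)C(C)(C)C)CC[C@@H]1[C@@H]23 | intermediate (not isolated)
35 | bridged enol ether (4β,14-epoxy-10(14)-ene), 9α-OH, 15-OTBDPS | C=C1C(=O)O[C@H]2[C@H]1[C@H](OC(=O)[C@H](C)CC)[C@@H](O)C1=CO[C@@]3(CO[Si](c4ccccc4)(c4ccccc4)C(C)(C)C)CC[C@@H]1[C@@H]23 | intermediate
36 | 9α-acetate, 15-OTBDPS | C=C1C(=O)O[C@H]2[C@H]1[C@H](OC(=O)[C@H](C)CC)[C@@H](OC(C)=O)C1=CO[C@@]3(CO[Si](c4ccccc4)(c4ccccc4)C(C)(C)C)CC[C@@H]1[C@@H]23 | intermediate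
37 | CNP0013863.3 | C=C1C(=O)O[C@H]2[C@H]1[C@H](OC(=O)[C@H](C)CC)[C@@H](OC(C)=O)C1=CO[C@@]3(CO)CC[C@@H]1[C@@H]23 | target

## Step count and risks

Total step count: 22. Longest linear sequence: 21 (steps 1–3 and 5–22; step 4 is a one-step side branch).

The three steps most likely to fail:

1. **Step 11.** The oxidative cyclisation may stall on the hindered, doubly allylically substituted enoate, or be outrun by alkyne oligomerisation. The fallback sets out from 16 and comes back at 20. CuBr·SMe2-catalysed 1,4-addition of vinylmagnesium bromide with TMSCl (THF, −78 °C) should enter anti to C14 and, after protonation, give the 1β-vinyl ester F1 (drawn as the cis isomer; the C5 epimer can be equilibrated with base). Hydrozirconation with Cp2Zr(H)Cl and iodinolysis with I2 should give the primary iodide F2. SmI2 with catalytic Fe(dbm)3 (THF, −30 °C) should then close the C3–C4 bond by intramolecular nucleophilic acyl substitution at the methyl ester and give 20.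

2. **Step 20.** Loss of the C9 hydroxyl by aldol-type dehydration, or migration of the C8 acyl group, may outrun the C10 epimerisation and ring closure. The fallback sets out from 33 and comes back at 35. CSA in MeOH/HC(OMe)3 should epimerise C10 through the methyl enol ether and trap the aldehyde as the bridged cyclic methyl acetal F3. TMSOTf with i-Pr2NEt (CH2Cl2, −78 °C; acetal ionisation and deprotonation at C10), followed by a citric acid wash to cleave the transient C9 trimethylsilyl ether, should give 35.

3. **Step 9.** Facial selectivity at C6 may erode in the aluminium-mediated addition. The fallback sets out from 12 and comes back at 14. A BF3·OEt2-mediated Mukaiyama aldol reaction with 1-methoxy-2-(phenylselanyl)-1-(trimethylsilyloxy)prop-1-ene (open transition state, in which 1,2-Felkin and 1,3-anti induction reinforce each other) should give the α-selanyl β-hydroxy ester F4. Oxidation with H2O2/pyridine and selenoxide syn-elimination toward the methyl group should give 14, which is lactonised to 15 as in step 9.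

## Further compounds

F1 | step 11 | 1β-vinyl methyl ester (1,4-adduct of 16, cis isomer) | COC(=O)[C@H]1[C@@H](C=C)[C@@H]2COC(C)(C)O[C@@H]2[C@@H](O[Si](C)(C)C(C)(C)C)[C@H]2CC(=O)O[C@H]12
F2 | step 11 | 1β-(2-iodoethyl) methyl ester | COC(=O)[C@H]1[C@@H](CCI)[C@@H]2COC(C)(C)O[C@@H]2[C@@H](O[Si](C)(C)C(C)(C)C)[C@H]2CC(=O)O[C@H]12
F3 | step 20 | bridged cyclic methyl acetal (4β,14-epoxy-14-methoxy, 10αH) | C=C1C(=O)O[C@H]2[C@H]1[C@H](OC(=O)[C@H](C)CC)[C@@H](O)[C@@H]1C(OC)O[C@@]3(CO[Si](c4ccccc4)(c4ccccc4)C(C)(C)C)CC[C@@H]1[C@@H]23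
F4 | step 9 | methyl 3-hydroxy-2-methyl-2-(phenylselanyl) ester (6α-OH, C5 epimers) | COC(=O)C(C)([Se]c1ccccc1)[C@@H](O)[C@H](CC(=O)OC(C)(C)C)[C@H](O[Si](C)(C)C(C)(C)C)[C@H]1OC(C)(C)OC[C@H]1C=C
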